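## Retrosynthetic overview

1. Target 20 comes from one acidic global deprotection of the bis-MOM/TBS-protected benzofuran 19.
2. The furan ring (formed last) is disconnected at O1–C2 and C2–aryl: Sonogashira coupling then 5-endo-dig cyclisation of o-ethynylphenol 9 with chromanyl triflate 17.
3. 9 comes from one-carbon homologation of salicylaldehyde 7; the 1,1-dimethylallyl group comes from an Eu-catalysed ortho-Claisen of prenyl ether 5, made from H-bond-differentiated 2,4,6-trihydroxybenzaldehyde.
4. 17 comes from triflation and steric 7-O-silylation of 2,2-dimethylchroman-5,7-diol; the pyran ring (formed first) comes from acid-catalysed condensation of C3-symmetric phloroglucinol with 2-methylbut-3-en-2-ol.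
5. Ring order: chroman pyran ring, then benzofuran furan ring; both trioxygenated benzene rings are bought.

Assumption: the target has no stereocentre (it is achiral), so "single enantiomer" requires no stereocontrol and the route delivers the compound as drawn.

## Route

Step 1
Reactants: 1 2,4,6-trihydroxybenzaldehyde; 2 chloromethyl methyl ether (MOMCl)
Product: 3 2-hydroxy-4,6-bis(methoxymethoxy)benzaldehyde
Conditions: MOMCl (2.2 equiv), i-Pr2NEt (2.5 equiv), CH2Cl2, 0 °C → rt
Reagents that add atoms: chloromethyl methyl ether, COCCl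
Why: Williamson-type O-alkylation takes the 4-OH and one ortho-OH, while the remaining ortho-OH is locked in the hydrogen bond to the aldehyde and stays free, which desymmetrises the phloroglucinol core.

Step 2
Reactants: 3 2-hydroxy-4,6-bis(methoxymethoxy)benzaldehyde; 4 1-bromo-3-methylbut-2-ene (prenyl bromide)
Product: 5 2,4-bis(methoxymethoxy)-6-[(3-methylbut-2-en-1-yl)oxy]benzaldehyde
Conditions: prenyl bromide (1.3 equiv), K2CO3, DMF, rt → 40 °C
Reagents that add atoms: prenyl bromide, CC(C)=CCBr
Why: Williamson ether synthesis (SN2) of the chelated phenoxide with a primary allylic bromide in a dipolar aprotic solvent gives the O-prenyl ether; MOM acetals are base-stable.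

Step 3
Reactants: 5 2,4-bis(methoxymethoxy)-6-[(3-methylbut-2-en-1-yl)oxy]benzaldehyde
Product: 7 2-hydroxy-4,6-bis(methoxymethoxy)-3-(2-methylbut-3-en-2-yl)benzaldehyde, via ortho-dienone 6 (not isolated)
Conditions: Eu(fod)3 (10 mol %), CHCl3, 55–60 °C
Reagents that add atoms: none
Why: Eu(III) chelated between C=O and the ether oxygen catalyses the aromatic Claisen [3,3] rearrangement into the only free ortho carbon with allyl inversion (prenyl → 1,1-dimethylallyl), and at 60 °C dienone 6 is expected to enolise to the H-bonded phenol faster than it undergoes Cope migration; no stereocentre remains.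

Step 4
Reactants: 7 2-hydroxy-4,6-bis(methoxymethoxy)-3-(2-methylbut-3-en-2-yl)benzaldehyde; 8 dimethyl (1-diazo-2-oxopropyl)phosphonate (Ohira–Bestmann reagent)
Product: 9 2-ethynyl-3,5-bis(methoxymethoxy)-6-(2-methylbut-3-en-2-yl)phenol
Conditions: 8 (1.5 equiv), K2CO3 (3 equiv), MeOH/THF, 0 °C → rt
Reagents that add atoms: dimethyl (1-diazo-2-oxopropyl)phosphonate, CC(=O)C(=[N+]=[N-])P(=O)(OC)OC
Why: Seyferth–Gilbert homologation in the Ohira–Bestmann variant (in-situ diazomethylphosphonate anion, HWE-type olefination, loss of N2 and 1,2-H shift) converts ArCHO to ArC≡CH under mild base that leaves MOM ethers and the alkene untouched.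

Step 5
Reactants: 10 benzene-1,3,5-triol (phloroglucinol); 11 2-methylbut-3-en-2-ol
Product: 13 2,2-dimethylchroman-5,7-diol, via 2-prenylphloroglucinol 12 (not isolated)
Conditions: Amberlyst 15, THF/heptane, 60–65 °C, 11 added slowly to 10 kept in excess
Reagents that add atoms: 2-methylbut-3-en-2-ol, CC(C)(O)C=C
Why: the acid resin ionises the tertiary allylic alcohol to the dimethylallyl cation, Friedel–Crafts prenylation of the C3-symmetric arene (all three CH positions equivalent) gives 12, and Markovnikov hydroalkoxylation of its trisubstituted alkene by the ortho-OH closes the 2,2-dimethylchroman; keeping the phenol in excess suppresses double annulation.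

Step 6
Reactants: 13 2,2-dimethylchroman-5,7-diol; 14 tert-butyldimethylsilyl chloride (TBSCl)
Product: 15 7-[(tert-butyldimethylsilyl)oxy]-2,2-dimethylchroman-5-ol
Conditions: TBSCl (1.0 equiv), imidazole, CH2Cl2/DMF, −20 → 0 °C
Reagents that add atoms: tert-butyldimethylsilyl chloride, CC(C)(C)[Si](C)(C)Cl
Why: sterically controlled O-silylation selects the unhindered 7-OH over the 5-OH, which is flanked by the C4 methylene; the minor regioisomer and bis-ether are separable and recyclable.

Step 7
Reactants: 15 7-[(tert-butyldimethylsilyl)oxy]-2,2-dimethylchroman-5-ol; 16 trifluoromethanesulfonic anhydride (Tf2O)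
Product: 17 7-[(tert-butyldimethylsilyl)oxy]-2,2-dimethylchroman-5-yl trifluoromethanesulfonate
Conditions: Tf2O (1.2 equiv), pyridine, CH2Cl2, 0 °C
Reagents that add atoms: trifluoromethanesulfonic anhydride, O=S(=O)(OS(=O)(=O)C(F)(F)F)C(F)(F)F
Why: O-sulfonylation of the remaining phenol turns the C5 oxygen into a cross-coupling leaving group; the aryl silyl ether tolerates Tf2O/pyridine.

Step 8
Reactants: 9 2-ethynyl-3,5-bis(methoxymethoxy)-6-(2-methylbut-3-en-2-yl)phenol; 17 7-[(tert-butyldimethylsilyl)oxy]-2,2-dimethylchroman-5-yl trifluoromethanesulfonate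
Product: 19 tert-butyl({5-[4,6-bis(methoxymethoxy)-7-(2-methylbut-3-en-2-yl)-1-benzofuran-2-yl]-2,2-dimethylchroman-7-yl}oxy)dimethylsilane, via diarylalkyne 18 (not isolated)
Conditions: Pd(PPh3)4 (5 mol %), CuI (10 mol %), Et3N, DMF, degassed, 60 → 80 °C
Reagents that add atoms: none
Why: Sonogashira coupling of the aryl triflate followed by Cu/Pd-promoted 5-endo-dig hydroalkoxylation (Cacchi-type heteroannulation) closes the furan through the only free phenol, the one next to the 1,1-dimethylallyl group, so a single benzofuran regioisomer forms.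

Step 9
Reactants: 19 tert-butyl({5-[4,6-bis(methoxymethoxy)-7-(2-methylbut-3-en-2-yl)-1-benzofuran-2-yl]-2,2-dimethylchroman-7-yl}oxy)dimethylsilane
Product: 20 5-[4,6-dihydroxy-7-(2-methylbut-3-en-2-yl)-1-benzofuran-2-yl]-2,2-dimethylchroman-7-ol (CNP0300714.0)
Conditions: HCl (3 M in MeOH), 45–50 °C
Reagents that add atoms: none
Why: acid-catalysed acetal methanolysis removes both MOM groups and the same medium solvolyses the aryl TBS ether, while the monosubstituted alkene of the 1,1-dimethylallyl group, the chroman and the benzofuran should resist dilute methanolic HCl at ≤50 °C.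

## Compound list

1 | 2,4,6-trihydroxybenzaldehyde | O=Cc1c(O)cc(O)cc1O | starting material
2 | chloromethyl methyl ether (MOMCl) | COCCl | starting material
3 | 2-hydroxy-4,6-bis(methoxymethoxy)benzaldehyde | O=Cc1c(O)cc(OCOC)cc1OCOC | intermediate
4 | 1-bromo-3-methylbut-2-ene (prenyl bromide) | CC(C)=CCBr | starting material
5 | 2,4-bis(methoxymethoxy)-6-[(3-methylbut-2-en-1-yl)oxy]benzaldehyde | O=Cc1c(OCC=C(C)C)cc(OCOC)cc1OCOC | intermediate
6 | ortho-dienone: 2,4-bis(methoxymethoxy)-5-(2-methylbut-3-en-2-yl)-6-oxocyclohexa-1,3-diene-1-carbaldehyde (racemic, not isolated) | O=CC1=C(OCOC)C=C(OCOC)C(C(C)(C)C=C)C1=O | intermediate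
7 | 2-hydroxy-4,6-bis(methoxymethoxy)-3-(2-methylbut-3-en-2-yl)benzaldehyde | O=Cc1c(O)c(C(C)(C)C=C)c(OCOC)cc1OCOC | intermediate
8 | dimethyl (1-diazo-2-oxopropyl)phosphonate (Ohira–Bestmann reagent) | CC(=O)C(=[N+]=[N-])P(=O)(OC)OC | starting material
9 | 2-ethynyl-3,5-bis(methoxymethoxy)-6-(2-methylbut-3-en-2-yl)phenol | C#Cc1c(O)c(C(C)(C)C=C)c(OCOC)cc1OCOC | intermediate
10 | benzene-1,3,5-triol (phloroglucinol) | Oc1cc(O)cc(O)c1 | starting material
11 | 2-methylbut-3-en-2-ol | CC(C)(O)C=C | starting material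
12 | 2-(3-methylbut-2-en-1-yl)benzene-1,3,5-triol (2-prenylphloroglucinol, not isolated) | CC(C)=CCc1c(O)cc(O)cc1O | intermediate
13 | 2,2-dimethylchroman-5,7-diol | CC1(C)CCc2c(O)cc(O)cc2O1 | intermediate
14 | tert-butyldimethylsilyl chloride (TBSCl) | CC(C)(C)[Si](C)(C)Cl | starting material
15 | 7-[(tert-butyldimethylsilyl)oxy]-2,2-dimethylchroman-5-ol | CC1(C)CCc2c(O)cc(O[Si](C)(C)C(C)(C)C)cc2O1 | intermediate
16 | trifluoromethanesulfonic anhydride (Tf2O) | O=S(=O)(OS(=O)(=O)C(F)(F)F)C(F)(F)F | starting material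
17 | 7-[(tert-butyldimethylsilyl)oxy]-2,2-dimethylchroman-5-yl trifluoromethanesulfonate | CC1(C)CCc2c(OS(=O)(=O)C(F)(F)F)cc(O[Si](C)(C)C(C)(C)C)cc2O1 | intermediate
18 | diarylalkyne: 2-({7-[(tert-butyldimethylsilyl)oxy]-2,2-dimethylchroman-5-yl}ethynyl)-3,5-bis(methoxymethoxy)-6-(2-methylbut-3-en-2-yl)phenol (not isolated) | C=CC(C)(C)c1c(O)c(C#Cc2cc(O[Si](C)(C)C(C)(C)C)cc3c2CCC(C)(C)O3)c(OCOC)cc1OCOC | intermediate
19 | tert-butyl({5-[4,6-bis(methoxymethoxy)-7-(2-methylbut-3-en-2-yl)-1-benzofuran-2-yl]-2,2-dimethylchroman-7-yl}oxy)dimethylsilane | C=CC(C)(C)c1c(OCOC)cc(OCOC)c2cc(-c3cc(O[Si](C)(C)C(C)(C)C)cc4c3CCC(C)(C)O4)oc12 | intermediate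
20 | 5-[4,6-dihydroxy-7-(2-methylbut-3-en-2-yl)-1-benzofuran-2-yl]-2,2-dimethylchroman-7-ol (achiral) | C=CC(C)(C)c1c(O)cc(O)c2cc(-c3cc(O)cc4c3CCC(C)(C)O4)oc12 | target

## Step count and risks

Total steps: 9 (convergent).
Longest linear sequence: 6 steps (1 → 3 → 5 → 7 → 9 → 19 → 20); the chroman branch is 3 steps (10 → 13 → 15 → 17) before the union.

Three steps most likely to fail:

First risk, step 3 (Claisen). The ortho-dienone 6 can drift by Cope shift to the para carbon and give the para-prenyl isomer instead of the ortho-1,1-dimethylallyl phenol. The fallback sets out from 3 and comes back at 7 without any sigmatropic step. NBS with catalytic i-Pr2NH in CH2Cl2 at −20 °C brominates ortho to the free phenol to give 3-bromo-2-hydroxy-4,6-bis(methoxymethoxy)benzaldehyde F1. A ligand-controlled γ-selective (branched) Suzuki–Miyaura allylation of F1 with commercial 3-methylbut-2-enylboronic acid pinacol ester (Pd(0)/bulky biarylphosphine, K3PO4, THF–H2O, 40–60 °C) then makes the aryl–CMe2 bond directly and delivers 7.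

Second risk, step 4 (Ohira–Bestmann). Under K2CO3/MeOH the aldehyde is a hindered, strongly deactivated phenoxide-aldehyde and may not homologate. The fallback sets out from 7 (and uses 17) and comes back at 19, bypassing 9 and step 8. Non-basic Ramirez olefination (CBr4, PPh3, Et3N buffer, CH2Cl2, 0 °C) of the H-bond-activated aldehyde gives 2-(2,2-dibromoethenyl)-3,5-bis(methoxymethoxy)-6-(2-methylbut-3-en-2-yl)phenol F2. Intramolecular Ullmann-type O-vinylation (CuI, K3PO4, THF, 80 °C) gives 2-bromo-4,6-bis(methoxymethoxy)-7-(2-methylbut-3-en-2-yl)-1-benzofuran F3. Miyaura borylation of 17 (B2pin2, Pd(dppf)Cl2, KOAc, dioxane, 90 °C) gives tert-butyl{[2,2-dimethyl-5-(4,4,5,5-tetramethyl-1,3,2-dioxaborolan-2-yl)chroman-7-yl]oxy}dimethylsilane F4. Suzuki coupling of F3 with F4 (Pd(dppf)Cl2, K3PO4, dioxane–H2O, 60 °C) gives 19.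

Third risk, step 8 (Sonogashira/cyclisation). The electron-rich, ortho-substituted aryl triflate may couple slowly, so the ethynylphenol cyclises to the 2-unsubstituted benzofuran or homocouples first. The fallback sets out from 9 and comes back at 19 by making that cyclisation the main path. CuI (10 mol %), Et3N, DMF, 60 °C converts 9 into 4,6-bis(methoxymethoxy)-7-(2-methylbut-3-en-2-yl)-1-benzofuran F5. C2-lithiation (n-BuLi, THF, −78 °C) and transmetalation with ZnCl2 give [4,6-bis(methoxymethoxy)-7-(2-methylbut-3-en-2-yl)-1-benzofuran-2-yl]zinc chloride F6. Negishi coupling of F6 with triflate 17 (Pd2(dba)3/XPhos, THF, 50 °C) gives 19.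

## Further compounds

F1 | step 3 | 3-bromo-2-hydroxy-4,6-bis(methoxymethoxy)benzaldehyde | O=Cc1c(O)c(Br)c(OCOC)cc1OCOC
F2 | step 4 | 2-(2,2-dibromoethenyl)-3,5-bis(methoxymethoxy)-6-(2-methylbut-3-en-2-yl)phenol | C=CC(C)(C)c1c(O)c(C=C(Br)Br)c(OCOC)cc1OCOC
F3 | step 4 | 2-bromo-4,6-bis(methoxymethoxy)-7-(2-methylbut-3-en-2-yl)-1-benzofuran | C=CC(C)(C)c1c(OCOC)cc(OCOC)c2cc(Br)oc12
F4 | step 4 | tert-butyl{[2,2-dimethyl-5-(4,4,5,5-tetramethyl-1,3,2-dioxaborolan-2-yl)chroman-7-yl]oxy}dimethylsilane | CC1(C)CCc2c(B3OC(C)(C)C(C)(C)O3)cc(O[Si](C)(C)C(C)(C)C)cc2O1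
F5 | step 8 | 4,6-bis(methoxymethoxy)-7-(2-methylbut-3-en-2-yl)-1-benzofuran | C=CC(C)(C)c1c(OCOC)cc(OCOC)c2ccoc12
F6 | step 8 | [4,6-bis(methoxymethoxy)-7-(2-methylbut-3-en-2-yl)-1-benzofuran-2-yl]zinc chloride | C=CC(C)(C)c1c(OCOC)cc(OCOC)c2cc([Zn]Cl)oc12
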